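**Retrosynthetic overview**
- C3 is set last but one, by catalyst-controlled iridium asymmetric hydrogenation of a (Z)-3-alkylidenephthalide, instead of the usual ketone reduction or sulfone olefination between a phthalide and a spiroketal piece.
- The alkylidenephthalide comes in one operation from 2-iodo-4,6-dimethoxybenzoic acid and a terminal alkyne by Sonogashira coupling and 5-exo-dig lactonisation, which also joins the two halves.
- The spiroketal comes from a one-flask three-component union: acetone N,N-dimethylhydrazone is alkylated on both methyl groups by two enantiopure terminal epoxides, then treated with acid.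
- Ring order: arene (bought), both spiroketal rings together, lactone ring, then C3–H; the spiro carbon is settled in the final acid equilibration and separation.

Assumption: the spiro carbon of a 1,6-dioxaspiro[4.4]nonane equilibrates under acid with no useful thermodynamic bias, so every spiroketal intermediate before the last step is carried as the (2R,7R) pair of C5 epimers (SMILES written without a spiro descriptor) and C5 is fixed in the last step.

**Step 1**
Reactants: 1 1-iodo-3,5-dimethoxybenzene
Product: 2 2-iodo-4,6-dimethoxybenzaldehyde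
Conditions: POCl3 (2 equiv), DMF, 0 → 90 °C; then ice-water
Reagents that add atoms: N,N-dimethylformamide CN(C)C=O; water O
Why: Vilsmeier–Haack formylation goes para to one methoxy and ortho to the other (next to iodine) rather than into the doubly flanked position between the two methoxy groups, as is established for the bromo analogue, and the aryl iodide is inert.

**Step 2**
Reactants: 2 2-iodo-4,6-dimethoxybenzaldehyde
Product: 3 2-iodo-4,6-dimethoxybenzoic acid
Conditions: NaClO2, NaH2PO4, 2-methyl-2-butene (10 equiv), t-BuOH/THF/H2O, rt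
Reagents that add atoms: sodium chlorite NaClO2 [Na+].[O-]Cl=O
Why: Pinnick oxidation converts the hindered aldehyde to the acid chemoselectively, and the alkene scavenger removes hypochlorous acid so the electron-rich ring is not chlorinated.

**Step 3**
Reactants: 4 6-chlorohex-1-yne
Product: 5 (6-chlorohex-1-yn-1-yl)trimethylsilane
Conditions: n-BuLi (1.05 equiv), THF, −78 °C; Me3SiCl, −78 °C → rt
Reagents that add atoms: chlorotrimethylsilane C[Si](C)(C)Cl
Why: Acetylide C-silylation masks the acidic alkyne C–H for the organometallic steps that follow, and the primary chloride does not react at −78 °C.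

**Step 4**
Reactants: 5 (6-chlorohex-1-yn-1-yl)trimethylsilane, 6 (R)-epichlorohydrin
Product: 8 (2R)-1-chloro-9-(trimethylsilyl)non-8-yn-2-ol, via Grignard reagent 7 (not isolated)
Conditions: Mg, I2 (cat.), THF, reflux; then CuI (10 mol%), 6 (0.85 equiv), −30 → 0 °C; cold 1 M HCl
Reagents that add atoms: none
Why: Grignard formation followed by CuI-catalysed SN2 opening of the epoxide at its unsubstituted CH2 breaks no bond to the stereocentre, so the R configuration of 6 is carried over unchanged (the CIP ranks also stay the same).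

**Step 5**
Reactants: 8 (2R)-1-chloro-9-(trimethylsilyl)non-8-yn-2-ol
Product: 9 trimethyl{7-[(2R)-oxiran-2-yl]hept-1-yn-1-yl}silane
Conditions: NaH (1.2 equiv), THF, 0 °C → rt
Reagents that add atoms: none
Why: Intramolecular Williamson etherification (alkoxide SN2 at CH2Cl) closes the epoxide without touching the carbinol centre, and a hydride base in an aprotic solvent leaves the C-silyl alkyne intact.

**Step 6**
Reactants: 9 trimethyl{7-[(2R)-oxiran-2-yl]hept-1-yn-1-yl}silane, 10 acetone N,N-dimethylhydrazone, 11 (R)-propylene oxide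
Product: 15 trimethyl{7-[(2R,7R)-7-methyl-1,6-dioxaspiro[4.4]nonan-2-yl]hept-1-yn-1-yl}silane (C5 epimers), via hydroxy hydrazone 12 (not isolated), via dihydroxy hydrazone 13 (not isolated), via dihydroxy ketone 14 (not isolated)
Conditions: 10 (1.2 equiv), LiN(iPr)2 (1.15 equiv), THF, −78 → 0 °C; 9 (1.0 equiv), 0 °C → rt; LiN(iPr)2 (1.3 equiv), −78 → 0 °C; 11 (2 equiv), 0 °C → rt; then 2 M aq. HCl, THF, rt
Reagents that add atoms: none
Why: Corey–Enders alkylation of the metalated hydrazone, done twice (the second deprotonation goes kinetically at the remaining methyl group), opens each epoxide at CH2 so that C2 and C7 come unchanged from 9 and 11, and acid then hydrolyses the hydrazone and closes the spiroketal under thermodynamic control, giving both C5 epimers in about equal amounts.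

**Step 7**
Reactants: 15 trimethyl{7-[(2R,7R)-7-methyl-1,6-dioxaspiro[4.4]nonan-2-yl]hept-1-yn-1-yl}silane (C5 epimers)
Product: 16 (2R,7R)-2-(hept-6-yn-1-yl)-7-methyl-1,6-dioxaspiro[4.4]nonane (C5 epimers)
Conditions: K2CO3 (0.2 equiv), MeOH, rt
Reagents that add atoms: none
Why: Base-catalysed methanolysis of the C(sp)–Si bond frees the terminal alkyne, and the spiroketal is stable to base.

**Step 8**
Reactants: 3 2-iodo-4,6-dimethoxybenzoic acid, 16 (2R,7R)-2-(hept-6-yn-1-yl)-7-methyl-1,6-dioxaspiro[4.4]nonane (C5 epimers)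
Product: 18 (3Z)-5,7-dimethoxy-3-{6-[(2R,7R)-7-methyl-1,6-dioxaspiro[4.4]nonan-2-yl]hexylidene}-2-benzofuran-1(3H)-one (C5″ epimers), via alkynylbenzoic acid 17 (not isolated)
Conditions: PdCl2(PPh3)2 (3 mol%), CuI (6 mol%), Et3N (5 equiv), degassed DMF, 60 °C
Reagents that add atoms: none
Why: Sonogashira coupling is followed in the same flask by 5-exo-dig anti addition of the ortho carboxylate across the new alkyne, which under amine-base conditions favours the five-membered (Z)-enol lactone over the 6-endo isocoumarin (neither methoxy group is conjugated to the alkyne carbon).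

**Step 9**
Reactants: 18 (3Z)-5,7-dimethoxy-3-{6-[(2R,7R)-7-methyl-1,6-dioxaspiro[4.4]nonan-2-yl]hexylidene}-2-benzofuran-1(3H)-one (C5″ epimers)
Product: 19 (3R)-5,7-dimethoxy-3-{6-[(2R,7R)-7-methyl-1,6-dioxaspiro[4.4]nonan-2-yl]hexyl}-2-benzofuran-1(3H)-one (C5″ epimers)
Conditions: [Ir(cod)(SpinPHOX)]B[3,5-(CF3)2C6H3]4 (1 mol%; SpinPHOX = spiro[4.4]nona-1,6-diene diphenylphosphine–oxazoline ligand, antipode chosen for 3R), H2 (30 bar), CH2Cl2, rt
Reagents that add atoms: none
Why: Iridium phosphine–oxazoline catalysed asymmetric hydrogenation of the geometrically pure (Z)-enol lactone is a known route to 3-alkylphthalides; the ligand antipode that delivers hydrogen to the Si face of C3 (checked first on the 3-butylidene model) sets 3R under catalyst control, and the homogeneous catalyst does not cleave the benzylic C–O bond.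

**Step 10**
Reactants: 19 (3R)-5,7-dimethoxy-3-{6-[(2R,7R)-7-methyl-1,6-dioxaspiro[4.4]nonan-2-yl]hexyl}-2-benzofuran-1(3H)-one (C5″ epimers)
Product: 20 (3R)-5,7-dimethoxy-3-{6-[(2R,5S,7R)-7-methyl-1,6-dioxaspiro[4.4]nonan-2-yl]hexyl}-2-benzofuran-1(3H)-one
Conditions: CSA (5 mol%), CH2Cl2, rt; preparative HPLC (silica, hexane/EtOAc); recovered (5″R) epimer put back through the same treatment twice
Reagents that add atoms: none
Why: Acid-catalysed spiroketal epimerisation through the ring-opened oxocarbenium ion gives the roughly 1:1 thermodynamic pair, from which the (5″S) diastereomer is separated while C3, C2″ and C7″ (none ionisable under these conditions) stay fixed, and recycling the other epimer raises the yield above one half.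

**Compound list**
1 | 1-iodo-3,5-dimethoxybenzene | COc1cc(I)cc(OC)c1 | starting material
2 | 2-iodo-4,6-dimethoxybenzaldehyde | COc1cc(I)c(C=O)c(OC)c1 | intermediate
3 | 2-iodo-4,6-dimethoxybenzoic acid | COc1cc(I)c(C(=O)O)c(OC)c1 | intermediate
4 | 6-chlorohex-1-yne | C#CCCCCCl | starting material
5 | (6-chlorohex-1-yn-1-yl)trimethylsilane | C[Si](C)(C)C#CCCCCCl | intermediate
6 | (R)-epichlorohydrin, (2R)-2-(chloromethyl)oxirane | ClC[C@H]1CO1 | starting material
7 | [6-(trimethylsilyl)hex-5-yn-1-yl]magnesium chloride | C[Si](C)(C)C#CCCCC[Mg]Cl | intermediate (not isolated)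
8 | (2R)-1-chloro-9-(trimethylsilyl)non-8-yn-2-ol | ClC[C@H](O)CCCCCC#C[Si](C)(C)C | intermediate
9 | trimethyl{7-[(2R)-oxiran-2-yl]hept-1-yn-1-yl}silane | C[Si](C)(C)C#CCCCCC[C@@H]1CO1 | intermediate
10 | acetone N,N-dimethylhydrazone, 1,1-dimethyl-2-(propan-2-ylidene)hydrazine | CC(C)=NN(C)C | starting material
11 | (R)-propylene oxide, (2R)-2-methyloxirane | C[C@@H]1CO1 | starting material
12 | (5R)-2-(2,2-dimethylhydrazinylidene)-12-(trimethylsilyl)dodec-11-yn-5-ol (lithium alkoxide in the flask) | CC(=NN(C)C)CC[C@H](O)CCCCCC#C[Si](C)(C)C | intermediate (not isolated)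
13 | (2R,8R)-5-(2,2-dimethylhydrazinylidene)-15-(trimethylsilyl)pentadec-14-yne-2,8-diol (dilithium dialkoxide before the acid is added) | C[C@@H](O)CCC(=NN(C)C)CC[C@H](O)CCCCCC#C[Si](C)(C)C | intermediate (not isolated)
14 | (2R,8R)-2,8-dihydroxy-15-(trimethylsilyl)pentadec-14-yn-5-one | C[C@@H](O)CCC(=O)CC[C@H](O)CCCCCC#C[Si](C)(C)C | intermediate (not isolated)
15 | trimethyl{7-[(2R,7R)-7-methyl-1,6-dioxaspiro[4.4]nonan-2-yl]hept-1-yn-1-yl}silane, C5 epimers about 1:1 | C[Si](C)(C)C#CCCCCC[C@@H]1CCC2(CC[C@@H](C)O2)O1 | intermediate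
16 | (2R,7R)-2-(hept-6-yn-1-yl)-7-methyl-1,6-dioxaspiro[4.4]nonane, C5 epimers about 1:1 | C#CCCCCC[C@@H]1CCC2(CC[C@@H](C)O2)O1 | intermediate
17 | 2,4-dimethoxy-6-{7-[(2R,7R)-7-methyl-1,6-dioxaspiro[4.4]nonan-2-yl]hept-1-yn-1-yl}benzoic acid, C5″ epimers | COc1cc(OC)c(C(=O)O)c(c1)C#CCCCCC[C@@H]1CCC2(CC[C@@H](C)O2)O1 | intermediate (not isolated)
18 | (3Z)-5,7-dimethoxy-3-{6-[(2R,7R)-7-methyl-1,6-dioxaspiro[4.4]nonan-2-yl]hexylidene}-2-benzofuran-1(3H)-one, C5″ epimers | O=C1O/C(=C\CCCCC[C@@H]2CCC3(CC[C@@H](C)O3)O2)c4cc(OC)cc(OC)c14 | intermediate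
19 | (3R)-5,7-dimethoxy-3-{6-[(2R,7R)-7-methyl-1,6-dioxaspiro[4.4]nonan-2-yl]hexyl}-2-benzofuran-1(3H)-one, C5″ epimers | COc1cc(OC)c2c(c1)[C@@H](CCCCCC[C@@H]1CCC3(CC[C@@H](C)O3)O1)OC2=O | intermediate
20 | (3R)-5,7-dimethoxy-3-{6-[(2R,5S,7R)-7-methyl-1,6-dioxaspiro[4.4]nonan-2-yl]hexyl}-2-benzofuran-1(3H)-one | COc1cc(OC)c2c(c1)[C@@H](CCCCCC[C@@H]1CC[C@]3(CC[C@@H](C)O3)O1)OC2=O | target

**Totals**
Total step count: 10. Longest linear sequence: 8 steps (from 4 through steps 3 to 10); the arene branch (steps 1 and 2) joins at step 8.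

**Three steps most likely to fail, each with a fallback**

Step 6 (three-component union). The second deprotonation or the second epoxide opening may be sluggish or unselective. The fallback sets out from 9 and comes back at 15. The dianion of methyl acetoacetate (NaH, then n-BuLi, THF, 0 °C) opens 9 at CH2 through its terminal carbon to give methyl (6R)-6-hydroxy-3-oxo-13-(trimethylsilyl)tridec-12-ynoate F1. NaOMe in MeOH with 11 then alkylates the active methylene, and the new alkoxide lactonises onto the ester to give (5R)-3-[(4R)-4-hydroxy-11-(trimethylsilyl)undec-10-ynoyl]-5-methyloxolan-2-one F2. Warm aqueous HCl hydrolyses the lactone, decarboxylates the keto acid to 14 and closes it to 15.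

Step 8 (coupling and lactonisation in one flask). The hindered iodo acid may couple poorly, or 6-endo closure to the isocoumarin may compete. The fallback sets out from 2 and 16 and comes back at 18. Sonogashira coupling of the aldehyde 2 with 16 (PdCl2(PPh3)2, CuI, Et3N, THF, rt) gives 2,4-dimethoxy-6-{7-[(2R,7R)-7-methyl-1,6-dioxaspiro[4.4]nonan-2-yl]hept-1-yn-1-yl}benzaldehyde F3. Oxidation as in step 2 gives 17, now isolated. DBU (10 mol%) in MeCN then closes 17 to 18, since purely base-catalysed cyclisation is selective for the five-membered (Z)-enol lactone.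

Step 9 (asymmetric hydrogenation). The enantioselectivity may fall short with the 5,7-dimethoxy pattern and the long chain, or the catalyst may be slowed by the spiroketal oxygens. The fallback sets out from 18 and comes back at 19. NaOMe in MeOH opens the enol lactone to methyl 2,4-dimethoxy-6-{7-[(2R,7R)-7-methyl-1,6-dioxaspiro[4.4]nonan-2-yl]heptanoyl}benzoate F4. Asymmetric transfer hydrogenation with RuCl(p-cymene)[(R,R)-TsDPEN] in HCO2H/Et3N reduces the aryl ketone, with the usual aryl/alkyl model predicting the R alcohol, to methyl 2-[(1R)-1-hydroxy-7-[(2R,7R)-7-methyl-1,6-dioxaspiro[4.4]nonan-2-yl]heptyl]-4,6-dimethoxybenzoate F5. F5 lactonises in the flask to 19.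

**Further compounds**
F1 | step 6 | methyl (6R)-6-hydroxy-3-oxo-13-(trimethylsilyl)tridec-12-ynoate | COC(=O)CC(=O)CC[C@H](O)CCCCCC#C[Si](C)(C)C
F2 | step 6 | (5R)-3-[(4R)-4-hydroxy-11-(trimethylsilyl)undec-10-ynoyl]-5-methyloxolan-2-one, C3 epimers | C[C@@H]1CC(C(=O)CC[C@H](O)CCCCCC#C[Si](C)(C)C)C(=O)O1
F3 | step 8 | 2,4-dimethoxy-6-{7-[(2R,7R)-7-methyl-1,6-dioxaspiro[4.4]nonan-2-yl]hept-1-yn-1-yl}benzaldehyde, C5″ epimers | COc1cc(OC)c(C=O)c(c1)C#CCCCCC[C@@H]1CCC2(CC[C@@H](C)O2)O1
F4 | step 9 | methyl 2,4-dimethoxy-6-{7-[(2R,7R)-7-methyl-1,6-dioxaspiro[4.4]nonan-2-yl]heptanoyl}benzoate, C5″ epimers | COC(=O)c1c(OC)cc(OC)cc1C(=O)CCCCCC[C@@H]1CCC2(CC[C@@H](C)O2)O1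
F5 | step 9 | methyl 2-[(1R)-1-hydroxy-7-[(2R,7R)-7-methyl-1,6-dioxaspiro[4.4]nonan-2-yl]heptyl]-4,6-dimethoxybenzoate, C5″ epimers | COC(=O)c1c(OC)cc(OC)cc1[C@H](O)CCCCCC[C@@H]1CCC2(CC[C@@H](C)O2)O1
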